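**Retrosynthetic overview** (labdane numbering: ring A = C1–C5, C10; ring B = C5–C10; C4 carries CH3 and the C18 acid, C8 carries CH3 and OAc, C9 carries the C11–C13 acid chain)
1. The target comes from a benzyl-protected 8-hydroxy trans-decalin by O-acetylation, double debenzylation and oxidation of C13.
2. Key disconnection C6–C7 (ring B, closed last): 6-endo-trig cyclisation of a primary C7 radical, released from a C7–SePh group next to the C8 carbinol, onto C6 of an exocyclic C5=C6 methylene on ring A.
3. Enabling feature: this C5=C6 methylene sits between the quaternary C4 and C10 of ring A, so only its C6 terminus can be attacked, and the C5 radical can take hydrogen only anti to the two axial methyl groups (trans ring fusion).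
4. C7–C8 by Felkin–Anh addition of PhSeCH2Li to a C8 methyl ketone; C9–C10 and the C5=C6 methylene together by an Ireland–Claisen rearrangement of a (cyclohexenyl)methyl ester; C5–C6 by Stille coupling of a ring A enol triflate.
5. Ring order: ring A first (from ethyl 2-oxocyclohexanecarboxylate, C4 set by auxiliary-controlled enamine methylation), then ring B by the key step.

Key step: step 11

Remark: in step 3 the face alkylated in valine-ester lithio-enamines depends on the donor additive; the combination (HMPA in toluene, an ether solvent, or else the D-valine ester) that gives the (R)-configured quaternary centre is the one meant.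

Step 1
Reactants: 1 ethyl 2-oxocyclohexane-1-carboxylate; 2 benzyl alcohol
Product: 3 benzyl 2-oxocyclohexane-1-carboxylate
Conditions: 4-(dimethylamino)pyridine (cat.), PhMe, reflux, EtOH distilled off
Reagents that add atoms: none
Why: Amine-catalysed transesterification of the β-keto ester, driven by removal of ethanol, should exchange ethyl for the benzyl ester that is later removed by hydrogenolysis without touching the tertiary acetate; no stereocentre is involved.

Step 2
Reactants: 3 benzyl 2-oxocyclohexane-1-carboxylate; 4 tert-butyl L-valinate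
Product: 5 benzyl 2-{[(2S)-1-tert-butoxy-3-methyl-1-oxobutan-2-yl]amino}cyclohex-1-ene-1-carboxylate
Conditions: BF3·OEt2 (cat.), PhH, reflux (Dean–Stark)
Reagents that add atoms: none
Why: Acid-catalysed condensation of the ketone with the primary amine under azeotropic removal of water (enamine formation) should give the conjugated vinylogous carbamate that places the chiral auxiliary next to C4.

Step 3
Reactants: 5 benzyl 2-{[(2S)-1-tert-butoxy-3-methyl-1-oxobutan-2-yl]amino}cyclohex-1-ene-1-carboxylate
Product: 8 benzyl (1R)-1-methyl-2-oxocyclohexane-1-carboxylate, via lithium aza-enolate 6 (not isolated), via methylated imine 7 (not isolated)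
Conditions: LiN(i-Pr)2, PhMe, HMPA (1 equiv), −78 °C; MeI; then 1 M HCl, rt
Reagents that add atoms: iodomethane (CI); water (O)
Why: Auxiliary-controlled C-alkylation of the chelated lithio-enamine (asymmetric enamine alkylation) should deliver the methyl group to the C4 face not screened by the valine isopropyl group, and acid hydrolysis of the imine should then release the (R)-configured quaternary keto ester and the recoverable auxiliary.

Step 4
Reactants: 8 benzyl (1R)-1-methyl-2-oxocyclohexane-1-carboxylate
Product: 10 benzyl (1R)-1,3-dimethyl-2-oxocyclohexane-1-carboxylate (C3 epimers), via lithium enolate 9 (not isolated)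
Conditions: LiN(i-Pr)2, THF, −78 °C; MeI, −78 → 0 °C
Reagents that add atoms: iodomethane (CI)
Why: Enolate alkylation at C10, the only enolisable position, should install the second methyl group, and the configuration of the new centre is irrelevant because it becomes trigonal in step 5.

Step 5
Reactants: 10 benzyl (1R)-1,3-dimethyl-2-oxocyclohexane-1-carboxylate (C3 epimers)
Product: 12 benzyl (1R)-1,3-dimethyl-2-{[(trifluoromethyl)sulfonyl]oxy}cyclohex-2-ene-1-carboxylate, via potassium enolate 11 (not isolated)
Conditions: KN(SiMe3)2, THF, −78 °C; PhNTf2, −78 → 0 °C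
Reagents that add atoms: N-phenylbis(trifluoromethanesulfonimide) (O=S(=O)(N(c1ccccc1)S(=O)(=O)C(F)(F)F)C(F)(F)F)
Why: O-sulfonylation of the potassium enolate (enol triflate formation) should give the tetrasubstituted C5=C10 enol triflate as a single regioisomer because C4 is quaternary.

Step 6
Reactants: 13 (tributylstannyl)methanol; 14 5-(benzyloxy)pentanoic acid
Product: 15 (tributylstannyl)methyl 5-(benzyloxy)pentanoate
Conditions: dicyclohexylcarbodiimide, 4-(dimethylamino)pyridine (cat.), CH2Cl2, 0 °C → rt
Reagents that add atoms: none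
Why: Steglich esterification should acylate the C6 oxygen before C6 is attached to ring A, so that a free C6 hydroxyl never sits next to the C18 ester, where it would lactonise.

Step 7
Reactants: 12 benzyl (1R)-1,3-dimethyl-2-{[(trifluoromethyl)sulfonyl]oxy}cyclohex-2-ene-1-carboxylate; 15 (tributylstannyl)methyl 5-(benzyloxy)pentanoate
Product: 16 benzyl (1R)-2-({[5-(benzyloxy)pentanoyl]oxy}methyl)-1,3-dimethylcyclohex-2-ene-1-carboxylate
Conditions: Pd(PPh3)4 (cat.), CuCl, LiCl, DMSO, 60 °C
Reagents that add atoms: none
Why: Stille cross-coupling in its CuCl/LiCl-accelerated form for congested enol triflates should transfer the α-acyloxymethyl group from tin to C5 in preference to butyl and give the allylic ester directly; no stereocentre is set.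

Step 8
Reactants: 16 benzyl (1R)-2-({[5-(benzyloxy)pentanoyl]oxy}methyl)-1,3-dimethylcyclohex-2-ene-1-carboxylate
Product: 20 (2R)-5-(benzyloxy)-2-[(1R,3R)-3-[(benzyloxy)carbonyl]-1,3-dimethyl-2-methylidenecyclohexyl]pentanoic acid, via lithium ester enolate 17 (not isolated), via silyl ketene acetal 18 (not isolated), via silyl ester 19 (not isolated)
Conditions: LiN(i-Pr)2, THF/DMPU (4:1), −78 °C; t-BuMe2SiCl, −78 °C → rt; PhMe, 90 °C; then 1 M HCl/THF
Reagents that add atoms: none
Why: Ireland–Claisen rearrangement through a chair transition state should form the C9–C10 bond and the exocyclic C5=C6 methylene in one event, with the ketene acetal geometry (C11 chain cis to OSi, from enolisation in THF/DMPU) fixing C9 relative to the quaternary C10, and with approach syn to the flat benzyl ester and anti to the C4 methyl fixing the ring face.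

Step 9
Reactants: 20 (2R)-5-(benzyloxy)-2-[(1R,3R)-3-[(benzyloxy)carbonyl]-1,3-dimethyl-2-methylidenecyclohexyl]pentanoic acid
Product: 22 benzyl (1R,3R)-3-[(3R)-6-(benzyloxy)-2-oxohexan-3-yl]-1,3-dimethyl-2-methylidenecyclohexane-1-carboxylate, via acid chloride 21 (not isolated)
Conditions: (COCl)2, DMF (cat.), CH2Cl2, 0 °C → rt; then Me2CuLi, Et2O, −78 °C
Reagents that add atoms: lithium dimethylcuprate ([Li+].C[Cu-]C)
Why: Acid chloride formation followed by acylation of the Gilman cuprate, a ketone synthesis that stops at the ketone and spares the hindered benzyl ester and the C9 centre, should give the C8 methyl ketone.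

Step 10
Reactants: 22 benzyl (1R,3R)-3-[(3R)-6-(benzyloxy)-2-oxohexan-3-yl]-1,3-dimethyl-2-methylidenecyclohexane-1-carboxylate
Product: 23 benzyl (1R,3R)-3-[(2S,3R)-6-(benzyloxy)-2-hydroxy-2-methyl-1-(phenylselanyl)hexan-3-yl]-1,3-dimethyl-2-methylidenecyclohexane-1-carboxylate
Conditions: (PhSe)2CH2, n-BuLi, THF, −78 °C (gives PhSeCH2Li); then the ketone, −78 °C
Reagents that add atoms: bis(phenylselanyl)methane (C([Se]c1ccccc1)[Se]c1ccccc1)
Why: Felkin–Anh 1,2-addition of the α-selanyl organolithium, anti to the very large quaternary C10 substituent on C9 and past the C9 hydrogen, should set the C8 carbinol centre with methyl and hydroxyl as in the target and place the radical precursor on C7.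

Step 11
Reactants: 23 benzyl (1R,3R)-3-[(2S,3R)-6-(benzyloxy)-2-hydroxy-2-methyl-1-(phenylselanyl)hexan-3-yl]-1,3-dimethyl-2-methylidenecyclohexane-1-carboxylate
Product: 24 benzyl (1R,4aS,5R,6R,8aR)-5-[3-(benzyloxy)propyl]-6-hydroxy-1,4a,6-trimethyldecahydronaphthalene-1-carboxylate
Conditions: (Me3Si)3SiH, azobis(isobutyronitrile) (cat.), PhH, 80 °C, slow addition, 0.005 M
Reagents that add atoms: none
Why: The silyl radical abstracts the phenylselanyl group from C7, the resulting primary β-hydroxyalkyl radical adds to C6, the unsubstituted terminus of the exocyclic C5=C6 alkene, and the tertiary C5 radical then takes a hydrogen atom from the silane and regenerates the chain carrier. The closest known reaction type is the silane- or stannane-mediated cyclisation of alkyl phenyl selenides onto 1,1-disubstituted alkenes, in which a 5-substituted hex-5-enyl radical closes in the endo sense. Ring B closes 6-endo-trig, because the alternative 5-exo attack would have to make a bond to C5 between the quaternary C4 and C10. The one new stereocentre, C5, is controlled by the axial methyl groups on C4 and C10, which screen the β face of the planar C5 radical, so hydrogen should arrive from the α face and give the trans ring fusion; C4, C8, C9 and C10 are not touched, and the C8 oxygen is kept as a free hydroxyl because it cannot undergo a 1,2-acyloxy shift. The selectivity needed is cyclisation before hydrogen transfer to the C7 radical, which should be secured by the conformationally restricted tether (quaternary C10, fully substituted C8), the chair-like transition state with the C9 chain equatorial, and slow addition of the poor hydrogen donor (Me3Si)3SiH.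

Step 12
Reactants: 24 benzyl (1R,4aS,5R,6R,8aR)-5-[3-(benzyloxy)propyl]-6-hydroxy-1,4a,6-trimethyldecahydronaphthalene-1-carboxylate
Product: 26 benzyl (1R,4aS,5R,6R,8aR)-6-acetoxy-5-[3-(benzyloxy)propyl]-1,4a,6-trimethyldecahydronaphthalene-1-carboxylate, via lithium alkoxide 25 (not isolated)
Conditions: LiN(SiMe3)2, THF, −78 °C; AcCl, −78 → 0 °C
Reagents that add atoms: acetyl chloride (CC(Cl)=O)
Why: O-acylation of the preformed lithium alkoxide, the usual answer to a hindered tertiary alcohol, should give the tertiary acetate with the C8 configuration unchanged because no bond to C8 is broken.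

Step 13
Reactants: 26 benzyl (1R,4aS,5R,6R,8aR)-6-acetoxy-5-[3-(benzyloxy)propyl]-1,4a,6-trimethyldecahydronaphthalene-1-carboxylate
Product: 27 (1R,4aS,5R,6R,8aR)-6-acetoxy-5-(3-hydroxypropyl)-1,4a,6-trimethyldecahydronaphthalene-1-carboxylic acid
Conditions: H2 (1 atm), 10% Pd/C, EtOAc/EtOH, rt
Reagents that add atoms: none
Why: Palladium-catalysed hydrogenolysis of the benzyl ether and the benzyl ester should free the C13 alcohol and the C18 acid in one operation, while the tertiary acetate has no benzylic or reducible bond and is left alone.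

Step 14
Reactants: 27 (1R,4aS,5R,6R,8aR)-6-acetoxy-5-(3-hydroxypropyl)-1,4a,6-trimethyldecahydronaphthalene-1-carboxylic acid
Product: 28 (1R,4aS,5R,6R,8aR)-6-acetoxy-5-(2-carboxyethyl)-1,4a,6-trimethyldecahydronaphthalene-1-carboxylic acid (CNP0196050.1)
Conditions: 2,2,6,6-tetramethylpiperidin-1-oxyl (cat.), PhI(OAc)2, MeCN/H2O (1:1), rt
Reagents that add atoms: water (O)
Why: Oxoammonium (TEMPO) oxidation of the primary alcohol through the aldehyde hydrate, with PhI(OAc)2 as terminal oxidant, should give the second carboxylic acid under near-neutral conditions that neither ionise nor hydrolyse the tertiary acetate.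

**Compound list**
1 | ethyl 2-oxocyclohexane-1-carboxylate | CCOC(=O)C1CCCCC1=O | starting material
2 | benzyl alcohol | OCc1ccccc1 | starting material
3 | benzyl 2-oxocyclohexane-1-carboxylate | O=C1CCCCC1C(=O)OCc1ccccc1 | intermediate
4 | tert-butyl L-valinate (tert-butyl (2S)-2-amino-3-methylbutanoate) | CC(C)[C@H](N)C(=O)OC(C)(C)C | starting material
5 | benzyl 2-{[(2S)-1-tert-butoxy-3-methyl-1-oxobutan-2-yl]amino}cyclohex-1-ene-1-carboxylate | CC(C)[C@H](NC1=C(CCCC1)C(=O)OCc1ccccc1)C(=O)OC(C)(C)C | intermediate
6 | N-lithio derivative (lithium aza-enolate) of enamine 5 | CC(C)[C@H](N([Li])C1=C(CCCC1)C(=O)OCc1ccccc1)C(=O)OC(C)(C)C | intermediate (not isolated)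
7 | benzyl (1R)-2-{[(2S)-1-tert-butoxy-3-methyl-1-oxobutan-2-yl]imino}-1-methylcyclohexane-1-carboxylate | CC(C)[C@H](N=C1CCCC[C@@]1(C)C(=O)OCc1ccccc1)C(=O)OC(C)(C)C | intermediate (not isolated)
8 | benzyl (1R)-1-methyl-2-oxocyclohexane-1-carboxylate | O=C1CCCC[C@@]1(C)C(=O)OCc1ccccc1 | intermediate
9 | lithium enolate of 8 (enolate towards C3) | [Li+].[O-]C1=CCCC[C@@]1(C)C(=O)OCc1ccccc1 | intermediate (not isolated)
10 | benzyl (1R)-1,3-dimethyl-2-oxocyclohexane-1-carboxylate (C3 epimers) | CC1CCC[C@@](C)(C(=O)OCc2ccccc2)C1=O | intermediate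
11 | potassium enolate of 10 | [K+].[O-]C1=C(C)CCC[C@@]1(C)C(=O)OCc1ccccc1 | intermediate (not isolated)
12 | benzyl (1R)-1,3-dimethyl-2-{[(trifluoromethyl)sulfonyl]oxy}cyclohex-2-ene-1-carboxylate | CC1=C(OS(=O)(=O)C(F)(F)F)[C@@](C)(CCC1)C(=O)OCc1ccccc1 | intermediate
13 | (tributylstannyl)methanol | CCCC[Sn](CCCC)(CCCC)CO | starting material
14 | 5-(benzyloxy)pentanoic acid | OC(=O)CCCCOCc1ccccc1 | starting material
15 | (tributylstannyl)methyl 5-(benzyloxy)pentanoate | CCCC[Sn](CCCC)(CCCC)COC(=O)CCCCOCc1ccccc1 | intermediate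
16 | benzyl (1R)-2-({[5-(benzyloxy)pentanoyl]oxy}methyl)-1,3-dimethylcyclohex-2-ene-1-carboxylate | CC1=C(COC(=O)CCCCOCc2ccccc2)[C@@](C)(CCC1)C(=O)OCc1ccccc1 | intermediate
17 | lithium ester enolate of 16 (C11 chain cis to O–Li) | [Li+].CC1=C(CO/C([O-])=C/CCCOCc2ccccc2)[C@@](C)(CCC1)C(=O)OCc1ccccc1 | intermediate (not isolated)
18 | tert-butyldimethylsilyl ketene acetal of 16 (C11 chain cis to OSi) | CC1=C(CO/C(O[Si](C)(C)C(C)(C)C)=C/CCCOCc2ccccc2)[C@@](C)(CCC1)C(=O)OCc1ccccc1 | intermediate (not isolated)
19 | tert-butyldimethylsilyl ester of acid 20 | C=C1[C@](C)(CCC[C@@]1(C)C(=O)OCc1ccccc1)[C@@H](CCCOCc1ccccc1)C(=O)O[Si](C)(C)C(C)(C)C | intermediate (not isolated)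
20 | (2R)-5-(benzyloxy)-2-[(1R,3R)-3-[(benzyloxy)carbonyl]-1,3-dimethyl-2-methylidenecyclohexyl]pentanoic acid | C=C1[C@](C)(CCC[C@@]1(C)C(=O)OCc1ccccc1)[C@@H](CCCOCc1ccccc1)C(=O)O | intermediate
21 | acid chloride of 20 | C=C1[C@](C)(CCC[C@@]1(C)C(=O)OCc1ccccc1)[C@@H](CCCOCc1ccccc1)C(=O)Cl | intermediate (not isolated)
22 | benzyl (1R,3R)-3-[(3R)-6-(benzyloxy)-2-oxohexan-3-yl]-1,3-dimethyl-2-methylidenecyclohexane-1-carboxylate | C=C1[C@](C)(CCC[C@@]1(C)C(=O)OCc1ccccc1)[C@@H](CCCOCc1ccccc1)C(C)=O | intermediate
23 | benzyl (1R,3R)-3-[(2S,3R)-6-(benzyloxy)-2-hydroxy-2-methyl-1-(phenylselanyl)hexan-3-yl]-1,3-dimethyl-2-methylidenecyclohexane-1-carboxylate | C=C1[C@](C)(CCC[C@@]1(C)C(=O)OCc1ccccc1)[C@@H](CCCOCc1ccccc1)[C@](C)(O)C[Se]c1ccccc1 | intermediate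
24 | benzyl (1R,4aS,5R,6R,8aR)-5-[3-(benzyloxy)propyl]-6-hydroxy-1,4a,6-trimethyldecahydronaphthalene-1-carboxylate | O[C@]1(C)CC[C@@H]2[C@](C)(CCC[C@@]2(C)C(=O)OCc2ccccc2)[C@H]1CCCOCc1ccccc1 | intermediate
25 | lithium alkoxide of 24 | [Li+].[O-][C@]1(C)CC[C@@H]2[C@](C)(CCC[C@@]2(C)C(=O)OCc2ccccc2)[C@H]1CCCOCc1ccccc1 | intermediate (not isolated)
26 | benzyl (1R,4aS,5R,6R,8aR)-6-acetoxy-5-[3-(benzyloxy)propyl]-1,4a,6-trimethyldecahydronaphthalene-1-carboxylate | CC(=O)O[C@]1(C)CC[C@@H]2[C@](C)(CCC[C@@]2(C)C(=O)OCc2ccccc2)[C@H]1CCCOCc1ccccc1 | intermediate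
27 | (1R,4aS,5R,6R,8aR)-6-acetoxy-5-(3-hydroxypropyl)-1,4a,6-trimethyldecahydronaphthalene-1-carboxylic acid | CC(=O)O[C@]1(C)CC[C@@H]2[C@](C)(CCC[C@@]2(C)C(=O)O)[C@H]1CCCO | intermediate
28 | (1R,4aS,5R,6R,8aR)-6-acetoxy-5-(2-carboxyethyl)-1,4a,6-trimethyldecahydronaphthalene-1-carboxylic acid | CC(=O)O[C@]1(C)CC[C@@H]2[C@](C)(CCC[C@@]2(C)C(=O)O)[C@H]1CCC(=O)O | target

Total step count: 14.
Longest linear sequence: 13 steps (steps 1–5 and 7–14, from 1 to 28); step 6 is a one-step side branch.

**Steps most likely to fail**

1. Step 8. What may go wrong: erosion of facial selectivity at C10, because the methyl/ester pair on C4 is only a modest controller; leakage through a boat transition state, which would invert C9; or decomposition of the hindered silyl ketene acetal before the congested bond forms. Fallback (reagent control in place of substrate control): starting from ester 16, enolisation with (4R,5R)-2-bromo-4,5-diphenyl-1,3-bis(4-methylphenylsulfonyl)-1,3,2-diazaborolidine and i-Pr2NEt in CH2Cl2 at −78 °C should give the chiral boron ketene acetal F1 (C11 chain cis to O–B; the antipodal controller is taken if it is the matched one). This should rearrange between −20 °C and room temperature to the acyloxyborane F2, and aqueous work-up rejoins the route at acid 20.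

2. Step 11. What may go wrong: hydrogen transfer to the C7 radical before the 6-endo closure, which has to pass a chair with a syn-axial CH3/CH3 contact between C8 and C10, or competing intramolecular hydrogen shifts. Fallback (polarity-reversed closure, with the C8 carbinol built afterwards): starting from ketone 22, kinetic enolisation on the methyl side (LiN(i-Pr)2, THF, −78 °C) and PhSeCl should give the α-phenylselanyl ketone F3. (Me3Si)3SiH with azobis(isobutyronitrile) should then close the electrophilic α-keto radical 6-endo onto the electron-rich methylene, with no syn-axial methyl pair in the transition state, to give the trans-decalone F4, in which C9 can be equilibrated with DBU to the equatorial chain. Wittig methylenation (Ph3P=CH2) should give the exocyclic alkene F5, and Mukaiyama hydration (Mn(dpm)3, PhSiH3, O2, i-PrOH), with oxygen entering C8 from the α face away from the axial C10 methyl, rejoins the route at alcohol 24.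

3. Step 7. What may go wrong: slow transmetalation of the sp3 acyloxymethyl group to palladium at the tetrasubstituted enol triflate flanked by a quaternary carbon, so that triflate hydrolysis or butyl transfer takes over. Fallback (nucleophilic vinylchromium addition in place of cross-coupling): starting from triflate 12, a Nozaki–Hiyama–Kishi reaction with formaldehyde (CrCl2, NiCl2 (cat.), paraformaldehyde, DMF, rt) should give the allylic alcohol benzyl (1R)-2-(hydroxymethyl)-1,3-dimethylcyclohex-2-ene-1-carboxylate F6. This is acylated at once, before it can lactonise onto the C18 ester, with acid 14 (dicyclohexylcarbodiimide, 4-(dimethylamino)pyridine, CH2Cl2, 0 °C), which rejoins the route at ester 16.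

**Further compounds**
F1 | step 8 | O-[(4R,5R)-4,5-diphenyl-1,3-bis(4-methylphenylsulfonyl)-1,3,2-diazaborolidin-2-yl] ketene acetal of ester 16 (C11 chain cis to O–B) | CC1=C(CO/C(OB2N(S(=O)(=O)c3ccc(C)cc3)[C@H](c3ccccc3)[C@@H](c3ccccc3)N2S(=O)(=O)c2ccc(C)cc2)=C/CCCOCc2ccccc2)[C@@](C)(CCC1)C(=O)OCc1ccccc1
F2 | step 8 | acyloxyborane of acid 20 with the same (4R,5R)-diazaborolidin-2-yl group | C=C1[C@](C)(CCC[C@@]1(C)C(=O)OCc1ccccc1)[C@@H](CCCOCc1ccccc1)C(=O)OB1N(S(=O)(=O)c2ccc(C)cc2)[C@H](c2ccccc2)[C@@H](c2ccccc2)N1S(=O)(=O)c1ccc(C)cc1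
F3 | step 11 | benzyl (1R,3R)-3-[(3R)-6-(benzyloxy)-2-oxo-1-(phenylselanyl)hexan-3-yl]-1,3-dimethyl-2-methylidenecyclohexane-1-carboxylate | C=C1[C@](C)(CCC[C@@]1(C)C(=O)OCc1ccccc1)[C@@H](CCCOCc1ccccc1)C(=O)C[Se]c1ccccc1
F4 | step 11 | benzyl (1R,4aS,5R,8aR)-5-[3-(benzyloxy)propyl]-1,4a-dimethyl-6-oxodecahydronaphthalene-1-carboxylate | O=C1CC[C@@H]2[C@](C)(CCC[C@@]2(C)C(=O)OCc2ccccc2)[C@H]1CCCOCc1ccccc1
F5 | step 11 | 6-methylidene analogue of F4 (trans-fused; ring centres arranged as in 24) | C=C1CC[C@@H]2[C@](C)(CCC[C@@]2(C)C(=O)OCc2ccccc2)[C@H]1CCCOCc1ccccc1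
F6 | step 7 | benzyl (1R)-2-(hydroxymethyl)-1,3-dimethylcyclohex-2-ene-1-carboxylate | CC1=C(CO)[C@@](C)(CCC1)C(=O)OCc1ccccc1
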